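## Retrosynthetic overview
- Side-chain carbons: sulcatone 1 + CH2O → (Mannich base 2) → α-methylene ketone 3.
- Key disconnection C8–CH2: enone 3 + kaempferol 4 → (ketiminium 5, enamine 6) → (S)-methyl ketone 7, by amine-catalysed conjugate addition at C8 with the stereocentre set by enantioselective enamine protonation.
- Isopropenyl C=CH2: Wittig methylenation 7 → target 8.
- Rings: none is formed; rings A, C and B are bought intact as achiral kaempferol.

Assumption: kaempferol (achiral, sold as a fine chemical) is accepted as a commercial starting material.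
Assumption: the (S)-diamine catalyst gives (S)-7; if the sense of induction proves opposite, its (R)-antipode (from D-tert-leucine) is used and nothing else changes.
Assumption: 7 is drawn and counted in its open keto form; its reversible ring closure onto the 7-OH (cyclic hemiketal) is treated as the same compound.
Catalyst of step 2: (S)-N1,N1-diethyl-3,3-dimethylbutane-1,2-diamine as its mono-TfOH salt, free base CCN(CC)C[C@@H](N)C(C)(C)C, made from L-tert-leucine.

## Route

Step 1
Reactants: 1 6-methylhept-5-en-2-one (sulcatone)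
Product: 3 6-methyl-3-methylidenehept-5-en-2-one, via Mannich base 2 (not isolated)
Conditions: (CH2O)n (1.5 equiv), PhNHMe·CF3CO2H (0.5 equiv), THF, reflux, 3 h; distil, keep cold over BHT
Reagents that add atoms: paraformaldehyde (formaldehyde equivalent), C=O
Why: Mannich-type α-methylenation, in which the ammonium salt turns formaldehyde into an iminium ion, the thermodynamically favoured more substituted enol of the methyl ketone attacks it through C3 to give 2, and β-elimination of N-methylaniline leaves the 1,1-disubstituted enone with no stereocentre.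

Step 2
Reactants: 3 6-methyl-3-methylidenehept-5-en-2-one; 4 kaempferol
Product: 7 8-[(2S)-2-acetyl-5-methylhex-4-en-1-yl]kaempferol, via ketiminium triflate 5 (not isolated), via enamine 6 (not isolated)
Conditions: 3 (1.3 equiv), (S)-H2NCH(t-Bu)CH2NEt2·TfOH (20 mol %), H2O (5 equiv), THF, 0 °C to rt, 48–72 h, argon
Reagents that add atoms: none
Why: Proposed new method: a Friedel–Crafts-type conjugate addition with enantioselective protonation, in which the primary amine condenses with 3 to ketiminium 5, the NEt2 arm takes the acidic 7-OH proton of 4 so that the phenoxide attacks the CH2 terminus through C8 (the site 5,7-dihydroxyflavones use in Mannich aminomethylation), rearomatisation leaves enamine 6 with the proton on the neighbouring Et2NH+ group, and that ammonium returns it to one face of the enamine carbon to set the (S) stereocentre before hydrolysis frees 7; the closest known reaction type is the primary-amine-catalysed conjugate addition/enantioselective enamine protonation of α-substituted acroleins and vinyl ketones with indoles, azoles and thiols, not yet shown for a phenolic C–H nucleophile or a flavonoid.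

Step 3
Reactants: 7 8-[(2S)-2-acetyl-5-methylhex-4-en-1-yl]kaempferol
Product: 8 8-[(2S)-5-methyl-2-(prop-1-en-2-yl)hex-4-en-1-yl]kaempferol (target, CNP0185677.2)
Conditions: Ph3PCH3Br (7.5 equiv), KN(SiMe3)2 (7 equiv), THF, 0 °C; add 7, 0 °C to rt, argon; aqueous NH4Cl
Reagents that add atoms: methyltriphenylphosphonium bromide, C[P+](c1ccccc1)(c1ccccc1)c1ccccc1.[Br-]
Why: Wittig methylenation of the only electrophilic carbonyl (the chromenone C4=O is a vinylogous ester made still less reactive once the excess ylide has deprotonated the four OH groups), run cold so that the α-stereocentre, at which no bond changes, keeps its (S) configuration.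

## Compound list
1 | 6-methylhept-5-en-2-one (sulcatone) | CC(=O)CCC=C(C)C | starting material
2 | 6-methyl-3-{[methyl(phenyl)amino]methyl}hept-5-en-2-one (racemic Mannich base) | CC(=O)C(CN(C)c1ccccc1)CC=C(C)C | intermediate
3 | 6-methyl-3-methylidenehept-5-en-2-one | CC(=O)C(=C)CC=C(C)C | intermediate
4 | kaempferol, 3,5,7-trihydroxy-2-(4-hydroxyphenyl)-4H-chromen-4-one | O=c1c(O)c(-c2ccc(O)cc2)oc2cc(O)cc(O)c12 | starting material
5 | N-[(2S)-1-(diethylamino)-3,3-dimethylbutan-2-yl]-6-methyl-3-methylidenehept-5-en-2-iminium triflate | C=C(CC=C(C)C)C(C)=[NH+][C@H](CN(CC)CC)C(C)(C)C.[O-]S(=O)(=O)C(F)(F)F | intermediate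
6 | 8-{2-[1-({(2S)-1-(diethylammonio)-3,3-dimethylbutan-2-yl}amino)ethylidene]-5-methylhex-4-en-1-yl}kaempferol triflate (catalyst-bound enamine) | CC(N[C@H](C[NH+](CC)CC)C(C)(C)C)=C(CC=C(C)C)Cc1c(O)cc(O)c2c(=O)c(O)c(-c3ccc(O)cc3)oc12.[O-]S(=O)(=O)C(F)(F)F | intermediate
7 | 8-[(2S)-2-acetyl-5-methylhex-4-en-1-yl]-3,5,7-trihydroxy-2-(4-hydroxyphenyl)-4H-chromen-4-one | CC(=O)[C@@H](CC=C(C)C)Cc1c(O)cc(O)c2c(=O)c(O)c(-c3ccc(O)cc3)oc12 | intermediate
8 | 3,5,7-trihydroxy-2-(4-hydroxyphenyl)-8-[(2S)-5-methyl-2-(prop-1-en-2-yl)hex-4-en-1-yl]-4H-chromen-4-one | C=C(C)[C@@H](CC=C(C)C)Cc1c(O)cc(O)c2c(=O)c(O)c(-c3ccc(O)cc3)oc12 | target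

## Count and risks
Total steps: 3. Longest linear sequence: 3 (1 → 3 → 7 → 8).

**Step 2 (the proposed new step, highest risk).** Possible failures:
- Low ee, because the neighbouring 7-OH can protonate the enamine without catalyst control.
- Some C6 isomer, to be removed by chromatography.
- Slow C–C bond formation.

Over-alkylation should be limited, because ring closure of 7 onto its 7-OH masks the phenol that activates C6.

Fallback with known chemistry, setting out from 3 and 4 and coming back at 7: kaempferol 4 is C-alkylated by enone 3 under plain base catalysis (Et3N, MeOH, rt to 40 °C), the long-established Michael addition of phloroglucinol-type phenoxides to enones. This gives racemic 8-(2-acetyl-5-methylhex-4-en-1-yl)kaempferol F1. Preparative chromatography on a chiral amylose phase (supercritical CO2/MeOH) separates 7 from its mirror image 8-[(2R)-2-acetyl-5-methylhex-4-en-1-yl]kaempferol F2. F2 is epimerised back to F1 with DBU in THF and recycled.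

**Step 3.** The tetra-phenoxide may be poorly soluble, conversion may stall, or the α-centre may partly epimerise under the large excess of ylide.

Fallback, setting out from 7 and coming back at 8: TBSCl/imidazole in DMF silylates the 3-, 7- and 4'-OH groups (the chelated 5-OH stays free) to give 8-[(2S)-2-acetyl-5-methylhex-4-en-1-yl]kaempferol 3,7,4'-tris(tert-butyldimethylsilyl) ether F3. This neutral, THF-soluble ketone needs only 2.2 equiv of salt-free Ph3P=CH2 (THF, −20 to 0 °C) and gives 8-[(2S)-5-methyl-2-(prop-1-en-2-yl)hex-4-en-1-yl]kaempferol 3,7,4'-tris(tert-butyldimethylsilyl) ether F4. Bu4NF buffered with AcOH (THF, 0 °C) then returns 8.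

**Step 1.** Some methylenation at C1, double methylenation, acid-induced reaction of the prenyl alkene with formaldehyde, or polymerisation of 3 on distillation.

Fallback, setting out from 1 and coming back at 3: a classical two-stage Mannich sequence. Me2NH·HCl, (CH2O)n and catalytic HCl in i-PrOH at reflux give 3-[(dimethylamino)methyl]-6-methylhept-5-en-2-one F5, freed from the minor C1 isomer by fractional distillation. MeI in Et2O gives 2-acetyl-N,N,N,5-tetramethylhex-4-en-1-aminium iodide F6. Aqueous NaHCO3/CH2Cl2 at rt eliminates trimethylamine to give regiopure 3.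

## Further compounds
F1 | step 2 | racemic 8-(2-acetyl-5-methylhex-4-en-1-yl)kaempferol | CC(=O)C(CC=C(C)C)Cc1c(O)cc(O)c2c(=O)c(O)c(-c3ccc(O)cc3)oc12
F2 | step 2 | 8-[(2R)-2-acetyl-5-methylhex-4-en-1-yl]kaempferol | CC(=O)[C@H](CC=C(C)C)Cc1c(O)cc(O)c2c(=O)c(O)c(-c3ccc(O)cc3)oc12
F3 | step 3 | 8-[(2S)-2-acetyl-5-methylhex-4-en-1-yl]kaempferol 3,7,4'-tris(tert-butyldimethylsilyl) ether | CC(=O)[C@@H](CC=C(C)C)Cc1c(O[Si](C)(C)C(C)(C)C)cc(O)c2c(=O)c(O[Si](C)(C)C(C)(C)C)c(-c3ccc(O[Si](C)(C)C(C)(C)C)cc3)oc12
F4 | step 3 | 8-[(2S)-5-methyl-2-(prop-1-en-2-yl)hex-4-en-1-yl]kaempferol 3,7,4'-tris(tert-butyldimethylsilyl) ether | C=C(C)[C@@H](CC=C(C)C)Cc1c(O[Si](C)(C)C(C)(C)C)cc(O)c2c(=O)c(O[Si](C)(C)C(C)(C)C)c(-c3ccc(O[Si](C)(C)C(C)(C)C)cc3)oc12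
F5 | step 1 | 3-[(dimethylamino)methyl]-6-methylhept-5-en-2-one | CC(=O)C(CN(C)C)CC=C(C)C
F6 | step 1 | 2-acetyl-N,N,N,5-tetramethylhex-4-en-1-aminium iodide | CC(=O)C(C[N+](C)(C)C)CC=C(C)C.[I-]
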